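Late in both earlier runs the percentages showed no steady drift, so I followed one molecule of solid substrate and asked where it ended and how long that ending took to show.

| flask | solid substrate | remark | time |
|---|---|---|---|
| west | 0.063 M | run made earlier |  |
| south | 0.14 M | run made earlier |  |
| flask | 0.094 M |  | 40 h |

- west (time / h: target / %, isomer of the product / %): 4.00: 63.2, 19.3; 8.00: 66.1, 20.2; 12.0: 67.5, 20.5; 15.0: 67.7, 21.3; 20.0: 68.1, 21.5; 25.0: 68.0, 21.9
- south (time / h: target / %, isomer of the product / %): 1.50: 42.8, 13.4; 5.00: 63.5, 21.1; 8.00: 66.2, 23.0; 12.0: 65.7, 20.3; 20.0: 65.7, 18.9; 25.0: 68.2, 23.9

(readings scatter by 1 percentage point)

1. which holds at 40 h: what has brought the reaction to rest, or that it has not come to rest (for what has run out or reacted, a solid counts together with what of it has only dissolved) (it is still moving / all of the solid substrate has reacted / forward and back rates have come level)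
2. amount of target at 40 h, in percent of the solid substrate charged
3. amount of isomer of the product at 40 h, in percent of the solid substrate charged

- given per volume of solution although it is solid: solid substrate
- at the start none of the solid substrate is in solution
- what has only dissolved of solid substrate counts as not reacted
- the reaction counts as stopped when no species that holds the solid substrate changes by six tenths of a point or more over the second half of the time

Step 1. I averaged the readings at 20.0 h and 25.0 h from both runs. This gave the molecule's chance of ending as target, L = 67.5 %, and as isomer of the product, M = 21.6 %. The charges differed 2.22-fold, yet the two runs' late averages for target lay 1.1 percentage points apart, about the scatter of a reading, so I carried L and M to the flask.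

Step 2. Two times then mattered: the asked time t = 40 h and a settling time. In the west run the gap to L shrank from 4.3 points at 4.00 h to 1.4 points at 8.00 h. That gave 3.56 h: the settling time τ, in which this gap falls by a factor e. It is a rough reading.

Step 3. In the flask, t/τ = 11.2, so t is far longer than τ. Carried over from the west run, this estimate put the gap at half of t at 0.048 points, inside the limit for a stopped reaction given in the conditions above. L and M together came to 89.1 %, short of the whole charge, so I committed to forward and back rates having come level, with target 67.5 % and isomer 21.6 %.

The forecast, close to these figures but not equal, gave forward and back rates have come level, target 67.6 % and isomer 21.6 %, on the grounds that “South reached its plateau by about 8 h and west by about 15–20 h”.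

The flask gives forward and back rates have come level, target 67.1 % and isomer 21.3 %.

    starting material ⇌ target (K = 22.0, k = 0.0437 /min)
    target ⇌ isomer of the product (K = 0.318, k = 0.307 /min)
    solid substrate ⇌ starting material, rate k3*(cs3 - [starting material]) while solid is left; crystals form when [starting material] > cs3 (solubility = 26.0 mM, k = 1.14 /min)
    starting material ⇌ dormant form (K = 2.80, k = 0.107 /min)

Target stays within 5 points of its answer down to at least 5.0 h, which is 1.40 settling times against this flask's 11.2. The isomer stops at 21.3 % because of the reverse step, isomer of the product to target: the run without that step reaches 100 %. This is thermodynamic control. For the neighbour read at 25 h, τ leaves a gap of 0.4 points at half its time, so I expected rest near L and M. It gives target 67.1 % and isomer 21.3 %.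

The data were generated by integration with constants of no real substance; scatter was added.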